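You have a neighbour of blue to reckon later, charged with 0.052 mol% of free catalyst, so take blue first as the pattern.

    substrate + free catalyst ⇌ catalyst intermediate A (K1 = 12 M⁻¹, k1 = 3500 M⁻¹ min⁻¹)
    partner + catalyst intermediate A → catalyst intermediate B (k2 = 93 M⁻¹ min⁻¹)
    catalyst intermediate B → by-product + catalyst intermediate C (k3 = 8.8 min⁻¹)
    catalyst intermediate C → free catalyst + target (k4 = 12 min⁻¹)
    catalyst intermediate C + catalyst intermediate C ⇌ resting dimer (K5 = 1900 M⁻¹, k5 = 370 M⁻¹ min⁻¹)
    partner → decomposed reagent (k6 = 5.0 × 10⁻⁴ min⁻¹)

in all of them: free catalyst 0.21 mol%

| charge | substrate | partner | time | remark |
|---|---|---|---|---|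
| grey | 0.10 M | 1.80 equiv (fed, over 0.800 h) | 1.0 h | a stirred flask in which partner is dosed at a steady rate over 0.800 h without added volume, worked up at 1.0 h |
| blue | 0.10 M | 1.80 equiv | 1.0 h | everything together in a closed stirred flask, run for 1.0 h |
| teal | 0.10 M (fed, over 0.800 h) | 1.80 equiv | 1.0 h | a stirred flask in which substrate is dosed at a steady rate over 0.800 h without added volume, worked up at 1.0 h |
| red | 0.10 M | 1.80 equiv |  | a single well-mixed tank run continuously and read at steady state, 1.0 h in it on average |

- the set-up with the highest amount of target at the outlet or at the end, in percent of the substrate put in ("none" if the first two lie within 2 percentage points) (grey / blue / teal / red / none)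
- amount of target at the outlet or at the end, in percent of the substrate put in, grey
- amount of target at the outlet or at the end, in percent of the substrate put in, blue
- amount of target at the outlet or at the end, in percent of the substrate put in, teal
- amount of target at the outlet or at the end, in percent of the substrate put in, red

- in percentages every species weighs as the substrate in it: one resting dimer counts as two
- a doubled species enters its step squared and goes two at a time
- the stated concentrations are those of everything mixed, before any reaction; amounts are the same in each set-up
- the feed brings no volume worth counting
- run time (grey): 1.0 h

The first step is a pre-equilibrium: its way back, at 292 min⁻¹, runs faster than capture by partner, at 16.7 min⁻¹. So reckon τ at the charge: 0.306 min, the round time, meaning the minutes one catalyst needs for one turn of the cycle. It sums the wait for partner, stretched by the catalyst sitting free, 0.110 min, and the lifetimes of catalyst intermediates B, 0.114 min, and C, 0.0833 min. The first two are alike, so you have no single rate-limiting step.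

Each round makes one target, so the yield is loading times time over τ, here 41.1%, with the resting dimer left out. Now iterate. Put that answer back as mean concentrations for blue, substrate 0.0794 M and partner 0.159 M. Then τ becomes 0.335 min and your estimate for blue is 37.6%.

The red tank works at its outlet, which you reckon from your blue estimate as substrate 0.0624 M and partner 0.142 M. Its τ is 0.373 min, so your estimate for red is 33.8%, less than your estimate for blue. Your reckoning stops short of grey and teal.

The forecast says grey 26.5%, blue 35.7%, teal 30%, red 33.2%, best blue, holding that “having everything present from the start wins”. Your blue stands higher.

The flasks give grey 26.7%, blue 35.6%, teal 28.9%, red 32.8%, so blue is best. Blue moves 5 points, beyond the forecast's range, at 0.18 mol% or 0.24 mol% of free catalyst.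

For the neighbour at 0.052 mol%, the τ of the charge gives 10.2%. Put back, that means substrate 0.0949 M and partner 0.175 M, so τ is 0.312 min and the reckoned yield 9.99%. That neighbour gives 9.70% of target, with 90% of its substrate still there.

The numbers stand for no real mixture; what happens was integrated by code.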